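## Analysis of the target

Balanophonin 25 is a neolignan built on a 2,3-dihydrobenzofuran. Ring B (O1, C2, C3, C3a, C7a) is fused to the benzene ring A (C3a, C4, C5, C6, C7, C7a). C2 carries the 4-hydroxy-3-methoxyphenyl ring C, C3 the hydroxymethyl carbon C9, C7 a methoxy group and C5 an (E)-propenal. The only stereocentres are the neighbouring C2 and C3; the structure as drawn is 2R,3S, so ring C and C9 lie on opposite faces of ring B (trans). The sensitive groups are the enal (Michael acceptor, open to a second olefination), the free phenol, and the C2–O1 bond, a para-hydroxybenzyl aryl ether that can ionise under acid once the phenol is free. The difficulty is to fix two contiguous benzylic centres in absolute terms, to close the aryl ether ring without disturbing either, and to bring the enal in late. The strategy rests on one positional fact: C7a, the ring A carbon bonded to O1, is para to C5. As long as C5 carries a carbonyl group, a fluoride on C7a is activated for displacement by the oxygen on C2. Ring A therefore has to be assembled as a 3,4,5-trisubstituted benzoate with the fluoride flanked by the C7 methoxy group and the C3a side chain.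

## Retrosynthetic reasoning

**25 to 24.** The O–protecting-group bonds are cut last. The ring C phenol is carried as a methoxymethyl ether and the C9 oxygen as a trityl ether, both of which fall to dilute aqueous acid in one operation. The forward step must free two hydroxyls without hydrating the enal or ionising C2–O1.

**24 to 22 and 23.** The enal C=C bond is cut, giving the C5 aldehyde 22 and the two-carbon stabilised ylide 23. The cut is made here because the aldehyde descends from the same C5 carbonyl that activates the ring closure, and because the enal then exists for only two steps. The forward Wittig reaction must give the E alkene and stop after one homologation.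

**22 to 21 to 20.** These are changes of oxidation state at the C5 carbon only: aldehyde from benzylic alcohol, alcohol from the methyl ester 20. The ester is kept up to this point because it is the activating group of the key step and tolerates every earlier reagent.

**20 to 18 (through alkoxide 19).** The C7a–O1 bond is cut. Cutting O1–C2 instead would mean a displacement at the stereocentre C2, a benzylic carbon on an electron-rich ring where ionisation would erode configuration. Cutting at the aromatic carbon leaves every bond to C2 and C3 intact. Ring B is thus opened to the fluoroarene alcohol 18, in which the fluoride on C7a is para to the ester. The forward step must use the C2 oxygen only. The C9 oxygen could reach C7a through a five-membered ring just as well, so it has to be blocked by a group that neither leaves nor migrates under base.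

**18 to 17 to 16.** The trityl ether is removed to give the 1,3-diol 17. The C9–O bond is traced back to the imide carbonyl of aldol adduct 16. The forward steps are a reductive cleavage of the auxiliary that spares the aryl ester, and a protection that distinguishes the primary from the secondary benzylic hydroxyl.

**16 to 11 and 13.** The C2–C3 bond is cut in the aldol sense, giving the arylacetyl imide 11 (ring A, C3, C9) and the protected vanillin 13 (ring C, C2). This is the only carbon–carbon bond between the two stereocentres, and a boron-mediated syn aldol sets both at once. The syn adduct is required: when the C2 oxygen and ring A are brought together for ring closure, the syn arrangement places ring C and C9 on opposite faces. The (R)-configured auxiliary 9 gives the enantiomer needed.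

**11 to 8 and 9; 8 to 7; 7 to 4 and 5 (through 6).** The imide N–acyl bond leads to acid 8 and oxazolidinone 9. The acid comes from tert-butyl ester 7, and the aryl–CH2 bond (C3a–C3) is cut to aryl bromide 4 and the zinc enolate 6 made from bromoacetate 5. A cross-coupling at this bond uses the one halogen of 4 that is not needed later and leaves the C–F bond alone.

**4 to 2 (through 3) to 1.** The C–F bond is traced to a C–N bond through diazonium salt 3, and the C–Br bond to bromination ortho to the amino group of 1. The amino group of the commercial aminobenzoate 1 directs the bromine to the right carbon, and afterwards becomes the fluoride.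

**13 to 12.** The aldehyde partner is vanillin 12 with its phenol protected.

## Alternatives that were turned down

**Alternative 1:** The disconnection cuts C3–C9 and C2–aryl across the C2=C3 bond of a preformed benzofuran. In the forward direction a 2-metalated benzofuran and the pinacol boronate of ring C form an ate complex. A π-allylpalladium electrophile (Pd2(dba)3 and the BINAP enantiomer that delivers the 2R,3R isomer) attacks C3 while ring C migrates from boron to C2. The product is 2-[(2R,3R)-5-(1,3-dioxolan-2-yl)-7-methoxy-2-[3-methoxy-4-(methoxymethoxy)phenyl]-3-(prop-2-en-1-yl)-2,3-dihydro-1-benzofuran-2-yl]-4,4,5,5-tetramethyl-1,3,2-dioxaborolane A1.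

- In its favour: both stereocentres arise in one catalytic enantioselective step, no auxiliary is used, and three simple pieces converge.
- Against it: A1 is still far from the target. The tertiary, benzylic, oxygen-bearing boronate has to be replaced by hydrogen with retention. The allyl group carries two carbons too many, so it must be isomerised into conjugation, cleaved and reduced. That sequence passes through a 3-formyl dihydrobenzofuran in which C3–H is acidic and O1 is a β leaving group, inviting epimerisation and ring opening. The enantioselection must also come from a ligand on an unsubstituted allyl fragment remote from C3, which nothing in this substrate assists.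
- Comparison: Alternative 1 is stronger in catalytic asymmetric induction and convergence. The chosen route offers an auxiliary of predictable sense, a C9 carbon that arrives at the right oxidation level, and a ring closure that cannot alter either centre.

**Alternative 2:** The disconnection cuts C2–C3 and O1–C2, so ring B comes from a ring A ortho-hydroxy nitrostyrene and a one-carbon ylide bearing ring C. In the forward direction Cs2CO3 generates the ylide from a benzylsulfonium salt of a chiral sulfide. Its carbon adds to the nitroalkene carbon that becomes C3, and the ring A phenoxide then displaces the sulfide at C2. The product is 4-[(2R,3S)-5-bromo-7-methoxy-3-(nitromethyl)-2,3-dihydro-1-benzofuran-2-yl]-2-methoxyphenyl 2,2-dimethylpropanoate A2.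

- In its favour: two bonds and the ring form in one step, and the C5 bromide allows a direct Heck reaction to the propenal. On paper this is the shortest route.
- Against it: after the conjugate addition the nitronate carbon and oxygen sit closer to the sulfonium carbon than the phenoxide does. Closure to a nitrocyclopropane or an isoxazoline N-oxide therefore competes. The absolute configuration depends on a stoichiometric chiral sulfide steering a semi-stabilised ylide, and the displacement at the benzylic C2 may not be cleanly invertive. The nitromethyl group of A2 needs a Nef reaction and a reduction, again through the fragile 3-formyl dihydrobenzofuran. The pivalate must be removed by base or hydride, which the enal does not tolerate.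
- Comparison: Alternative 2 is stronger in step count. The chosen route offers a ring closure with one possible nucleophile and one possible electrophilic carbon, and secure absolute control.

**Alternative 3:** The disconnection cuts C3a–C7a and C6–C7, so ring A is built from a furan and an alkyne. In the forward direction Ph3PAuNTf2 activates an ethynyl ether on the C2 oxygen. The furan carbon that becomes C3a attacks the oxygen-bearing alkyne carbon, and the furan opens, recloses onto the terminal alkyne carbon and aromatises. The product is (2R,3S)-5-(1,3-dioxolan-2-yl)-2-[3-methoxy-4-(methoxymethoxy)phenyl]-3-[(methoxymethoxy)methyl]-2,3-dihydro-1-benzofuran-7-ol A3.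

- In its favour: the arene is made de novo with its oxygen exactly at C7, the conditions are neutral and catalytic, and the stereocentres are not involved. No aryl fluoride is needed.
- Against it: the gold substrate must already contain C2 and C3 in the right configuration, so the same aldol problem remains, now with a furylacetyl unit. It also needs an ethynyl ether on a secondary benzylic oxygen. Such ethers take extra steps to make, and with a hydrogen on C3 this one is expected to lose ketene by a retro-ene path and to hydrate easily. The C5 substituent requires a 2,4-disubstituted furan, which is less accessible than the 2,5 pattern. Two acetal-type protecting groups must survive a cationic monovalent gold catalyst, and A3 still needs O-methylation.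
- Comparison: Alternative 3 is stronger in how much of ring A it constructs in one step. The chosen route buys ring A, so its uncertain step is a classical substitution on a robust substrate, and it is shorter.

Key step: step 10

Remark on the chemistry: the target is read as the (2R,3S)-trans isomer with an E enal. The C9 oxygen is carried as a trityl ether, not an acetal, because trityl goes onto the primary hydroxyl selectively in one step, cannot migrate to the neighbouring alkoxide, and leaves under milder acid.

## Route

Step 1
Reactants: 1 methyl 4-amino-3-methoxybenzoate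
Product: 2 methyl 4-amino-3-bromo-5-methoxybenzoate
Conditions: NBS (1.05 equiv), MeCN, 0 °C to rt
Reagents that add atoms: N-bromosuccinimide, O=C1CCC(=O)N1Br
Why: Electrophilic aromatic bromination; the amino group is the strongest director and its para position is blocked by the ester, so bromine should enter the one free ortho position.

Step 2
Reactants: 2 methyl 4-amino-3-bromo-5-methoxybenzoate
Product: 4 methyl 3-bromo-4-fluoro-5-methoxybenzoate, via arenediazonium tetrafluoroborate 3 (not isolated)
Conditions: NOBF4, CH2Cl2, 0 °C; then 1,2-dichlorobenzene, CH2Cl2 distilled off, 110 °C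
Reagents that add atoms: nitrosonium tetrafluoroborate, N#[O+].F[B-](F)(F)F
Why: Balz–Schiemann reaction; the nitrosonium salt diazotises the weakly basic aniline without water, and heating 3 expels N2 while fluoride passes from BF4− to the aryl carbon. The ester, bromide and methyl ether are inert.

Step 3
Reactants: 4 methyl 3-bromo-4-fluoro-5-methoxybenzoate; 5 tert-butyl bromoacetate
Product: 7 methyl 3-(2-tert-butoxy-2-oxoethyl)-4-fluoro-5-methoxybenzoate, via Reformatsky reagent 6 (not isolated)
Conditions: 5, Zn dust, Me3SiCl (cat.), THF, 40 °C; then 4, Pd2(dba)3 (1 mol %), XPhos (2.5 mol %), THF, 60 °C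
Reagents that add atoms: none
Why: Negishi-type α-arylation of a zinc ester enolate; zerovalent palladium inserts into C–Br and not C–F, and transmetalation with 6 followed by reductive elimination forms the aryl–CH2 bond. The zinc enolate is mild enough to spare both esters and should stop at monoarylation.

Step 4
Reactants: 7 methyl 3-(2-tert-butoxy-2-oxoethyl)-4-fluoro-5-methoxybenzoate
Product: 8 [2-fluoro-3-methoxy-5-(methoxycarbonyl)phenyl]acetic acid
Conditions: CF3CO2H, CH2Cl2 (1:3), rt
Reagents that add atoms: none
Why: Acidolysis of the tert-butyl ester through the tert-butyl cation (lost as isobutene); the methyl ester, aryl fluoride and methyl ether are untouched.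

Step 5
Reactants: 8 [2-fluoro-3-methoxy-5-(methoxycarbonyl)phenyl]acetic acid; 9 (R)-4-benzyl-2-oxazolidinone
Product: 11 methyl 3-{2-[(4R)-4-benzyl-2-oxo-1,3-oxazolidin-3-yl]-2-oxoethyl}-4-fluoro-5-methoxybenzoate, via mixed pivalic anhydride 10 (not isolated)
Conditions: t-BuCOCl, Et3N, THF, −20 °C; then 9, LiCl, −20 °C to rt
Reagents that add atoms: none
Why: N-acylation through the mixed anhydride 10; the hindered pivaloyl carbonyl directs the oxazolidinone to the arylacetyl carbonyl. No strong base is present that could enolise the acidic arylacetyl CH2 or attack the methyl ester.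

Step 6
Reactants: 12 vanillin
Product: 13 3-methoxy-4-(methoxymethoxy)benzaldehyde
Conditions: MeOCH2Cl, i-Pr2NEt, CH2Cl2, 0 °C to rt
Reagents that add atoms: chloromethyl methyl ether, COCCl
Why: O-alkylation of the phenol; the aryl methoxymethyl ether tolerates boron enolates, hydride, amide base and ylide, and falls to dilute acid at the end.

Step 7
Reactants: 11 methyl 3-{2-[(4R)-4-benzyl-2-oxo-1,3-oxazolidin-3-yl]-2-oxoethyl}-4-fluoro-5-methoxybenzoate; 13 3-methoxy-4-(methoxymethoxy)benzaldehyde
Product: 16 methyl 3-[(2R,3R)-1-[(4R)-4-benzyl-2-oxo-1,3-oxazolidin-3-yl]-3-hydroxy-3-[3-methoxy-4-(methoxymethoxy)phenyl]-1-oxopropan-2-yl]-4-fluoro-5-methoxybenzoate, via dibutylboron Z-enolate 14 (not isolated), via dibutylboron aldolate 15 (not isolated)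
Conditions: Bu2BOTf (1.2 equiv), i-Pr2NEt (1.4 equiv), CH2Cl2, −78 to 0 °C; 13, −78 to 0 °C; then pH 7 buffer, MeOH, 30% H2O2, 0 °C
Reagents that add atoms: none
Why: Evans syn aldol; the Z boron enolate 14 adds to 13 through a closed chair transition state in which the benzyl group of the (R)-auxiliary shields one enolate face. This sets the (2R,3R) syn pair, the mirror image of what the (S)-auxiliary gives, so both centres are arranged as in the target. Oxidative work-up cleaves the O–B bond of 15.

Step 8
Reactants: 16 methyl 3-[(2R,3R)-1-[(4R)-4-benzyl-2-oxo-1,3-oxazolidin-3-yl]-3-hydroxy-3-[3-methoxy-4-(methoxymethoxy)phenyl]-1-oxopropan-2-yl]-4-fluoro-5-methoxybenzoate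
Product: 17 methyl 3-[(1R,2S)-1,3-dihydroxy-1-[3-methoxy-4-(methoxymethoxy)phenyl]propan-2-yl]-4-fluoro-5-methoxybenzoate
Conditions: NaBH4, THF/H2O (3:1), 0 °C to rt
Reagents that add atoms: none
Why: Reductive cleavage of the activated exocyclic imide carbonyl through the aldehyde to the primary alcohol, releasing the auxiliary; the aromatic methyl ester is inert to NaBH4 under these conditions. No bond at either stereocentre is touched, and the descriptor at the aryl-bearing carbon changes from R to S only because the priorities of its neighbours change.

Step 9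
Reactants: 17 methyl 3-[(1R,2S)-1,3-dihydroxy-1-[3-methoxy-4-(methoxymethoxy)phenyl]propan-2-yl]-4-fluoro-5-methoxybenzoate
Product: 18 methyl 4-fluoro-3-[(1R,2S)-1-hydroxy-1-[3-methoxy-4-(methoxymethoxy)phenyl]-3-(triphenylmethoxy)propan-2-yl]-5-methoxybenzoate
Conditions: Ph3CCl, Et3N, DMAP (cat.), CH2Cl2, 0 °C to rt
Reagents that add atoms: trityl chloride, ClC(c1ccccc1)(c1ccccc1)c1ccccc1
Why: Tritylation is selective for the primary hydroxyl over the hindered secondary benzylic one on steric grounds. The trityl ether cannot migrate to the neighbouring alkoxide and withstands base, hydride and ylide.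

Step 10
Reactants: 18 methyl 4-fluoro-3-[(1R,2S)-1-hydroxy-1-[3-methoxy-4-(methoxymethoxy)phenyl]-3-(triphenylmethoxy)propan-2-yl]-5-methoxybenzoate
Product: 20 methyl (2R,3S)-7-methoxy-2-[3-methoxy-4-(methoxymethoxy)phenyl]-3-[(triphenylmethoxy)methyl]-2,3-dihydro-1-benzofuran-5-carboxylate, via potassium alkoxide 19 (not isolated)
Conditions: KN(SiMe3)2 (1.1 equiv), 18-crown-6 (1.1 equiv), THF, 0 °C to 40 °C
Reagents that add atoms: none
Why: Intramolecular nucleophilic aromatic substitution: the amide base converts the C2 hydroxyl into alkoxide 19, whose oxygen adds to C7a to give a Meisenheimer anion with its charge on C7, C3a and C5 and, from C5, on the ester carbonyl; loss of fluoride then restores ring A and forms C7a–O1. The closest known reaction type is the closure of alkoxides onto fluoroarenes activated by a para acyl group, an established way to 2,3-dihydrobenzofurans. Ring B closes in a 5-exo mode, since the C–F bond that breaks and the C7a=C7 π bond that first takes up the electrons both lie outside the new five-membered ring. No stereocentre is created and no bond to C2 or C3 is broken, so the (1R,2S) syn arrangement of 18 becomes the (2R,3S) trans ring, with ring C and C9 on opposite faces once O1 and ring A are joined. The step needs chemoselectivity for the C2 oxygen, secured by the trityl ether on C9, which can neither ionise to an alkoxide nor migrate. It needs regioselectivity for C7a, secured because fluoride is the only leaving group on ring A and sits para to the ester. Fluoride is the best leaving group for a rate-limiting addition, the crown ether frees the alkoxide from its counter-ion, and one equivalent of base avoids deprotonation at C3 of the product. The ester is a sufficient acceptor that is not itself consumed by an intramolecular alkoxide, because the ring-closing attack is much faster than intermolecular acyl transfer at this dilution.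

Step 11
Reactants: 20 methyl (2R,3S)-7-methoxy-2-[3-methoxy-4-(methoxymethoxy)phenyl]-3-[(triphenylmethoxy)methyl]-2,3-dihydro-1-benzofuran-5-carboxylate
Product: 21 [(2R,3S)-7-methoxy-2-[3-methoxy-4-(methoxymethoxy)phenyl]-3-[(triphenylmethoxy)methyl]-2,3-dihydro-1-benzofuran-5-yl]methanol
Conditions: i-Bu2AlH (2.5 equiv), CH2Cl2, −78 to 0 °C; aq. potassium sodium tartrate
Reagents that add atoms: none
Why: Hydride reduction of the aryl ester to the benzylic alcohol; all ethers in the molecule are inert to the reagent at this temperature.

Step 12
Reactants: 21 [(2R,3S)-7-methoxy-2-[3-methoxy-4-(methoxymethoxy)phenyl]-3-[(triphenylmethoxy)methyl]-2,3-dihydro-1-benzofuran-5-yl]methanol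
Product: 22 (2R,3S)-7-methoxy-2-[3-methoxy-4-(methoxymethoxy)phenyl]-3-[(triphenylmethoxy)methyl]-2,3-dihydro-1-benzofuran-5-carbaldehyde
Conditions: MnO2 (activated, excess), CH2Cl2, rt
Reagents that add atoms: none
Why: Selective oxidation of a benzylic alcohol to the aldehyde without over-oxidation; 21 has no other free hydroxyl.

Step 13
Reactants: 22 (2R,3S)-7-methoxy-2-[3-methoxy-4-(methoxymethoxy)phenyl]-3-[(triphenylmethoxy)methyl]-2,3-dihydro-1-benzofuran-5-carbaldehyde; 23 (triphenylphosphoranylidene)acetaldehyde
Product: 24 (2E)-3-[(2R,3S)-7-methoxy-2-[3-methoxy-4-(methoxymethoxy)phenyl]-3-[(triphenylmethoxy)methyl]-2,3-dihydro-1-benzofuran-5-yl]prop-2-enal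
Conditions: 23 (1.3 equiv), toluene, 80 °C
Reagents that add atoms: none
Why: Wittig reaction with a stabilised ylide, which gives the E alkene. The aromatic aldehyde is more electrophilic than the conjugated product enal, so a small excess of ylide should limit a second homologation.

Step 14
Reactants: 24 (2E)-3-[(2R,3S)-7-methoxy-2-[3-methoxy-4-(methoxymethoxy)phenyl]-3-[(triphenylmethoxy)methyl]-2,3-dihydro-1-benzofuran-5-yl]prop-2-enal
Product: 25 balanophonin, (2E)-3-[(2R,3S)-2-(4-hydroxy-3-methoxyphenyl)-3-(hydroxymethyl)-7-methoxy-2,3-dihydro-1-benzofuran-5-yl]prop-2-enal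
Conditions: 3 M aq. HCl, THF, rt to 40 °C
Reagents that add atoms: none
Why: Acid hydrolysis; the aryl methoxymethyl acetal and the trityl ether both cleave through stabilised cations under dilute acid. The trans ring is the thermodynamically preferred arrangement at C2 and C3, so the configuration should persist.

## Compound list

1 | methyl 4-amino-3-methoxybenzoate | COC(=O)c1ccc(N)c(OC)c1 | starting material
2 | methyl 4-amino-3-bromo-5-methoxybenzoate | COC(=O)c1cc(Br)c(N)c(OC)c1 | intermediate
3 | 2-bromo-6-methoxy-4-(methoxycarbonyl)benzenediazonium tetrafluoroborate | COC(=O)c1cc(Br)c([N+]#N)c(OC)c1.F[B-](F)(F)F | intermediate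
4 | methyl 3-bromo-4-fluoro-5-methoxybenzoate | COC(=O)c1cc(Br)c(F)c(OC)c1 | intermediate
5 | tert-butyl bromoacetate | CC(C)(C)OC(=O)CBr | starting material
6 | bromo(2-tert-butoxy-2-oxoethyl)zinc | CC(C)(C)OC(=O)C[Zn]Br | intermediate
7 | methyl 3-(2-tert-butoxy-2-oxoethyl)-4-fluoro-5-methoxybenzoate | COC(=O)c1cc(CC(=O)OC(C)(C)C)c(F)c(OC)c1 | intermediate
8 | [2-fluoro-3-methoxy-5-(methoxycarbonyl)phenyl]acetic acid | COC(=O)c1cc(CC(=O)O)c(F)c(OC)c1 | intermediate
9 | (R)-4-benzyl-2-oxazolidinone | C1[C@H](NC(=O)O1)Cc1ccccc1 | starting material
10 | [2-fluoro-3-methoxy-5-(methoxycarbonyl)phenyl]acetic 2,2-dimethylpropanoic anhydride | COC(=O)c1cc(CC(=O)OC(=O)C(C)(C)C)c(F)c(OC)c1 | intermediate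
11 | methyl 3-{2-[(4R)-4-benzyl-2-oxo-1,3-oxazolidin-3-yl]-2-oxoethyl}-4-fluoro-5-methoxybenzoate | COC(=O)c1cc(CC(=O)N2C(=O)OC[C@H]2Cc2ccccc2)c(F)c(OC)c1 | intermediate
12 | vanillin | COc1cc(C=O)ccc1O | starting material
13 | 3-methoxy-4-(methoxymethoxy)benzaldehyde | COCOc1ccc(C=O)cc1OC | intermediate
14 | methyl 3-[(Z)-2-[(4R)-4-benzyl-2-oxo-1,3-oxazolidin-3-yl]-2-[(dibutylboranyl)oxy]ethenyl]-4-fluoro-5-methoxybenzoate | CCCCB(CCCC)O/C(=C\c1cc(C(=O)OC)cc(OC)c1F)N1C(=O)OC[C@H]1Cc1ccccc1 | intermediate
15 | O-dibutylboranyl derivative of 16 (boron aldolate, 2R,3R) | COc1cc([C@H](OB(CCCC)CCCC)[C@H](C(=O)N2C(=O)OC[C@H]2Cc2ccccc2)c2cc(C(=O)OC)cc(OC)c2F)ccc1OCOC | intermediate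
16 | methyl 3-[(2R,3R)-1-[(4R)-4-benzyl-2-oxo-1,3-oxazolidin-3-yl]-3-hydroxy-3-[3-methoxy-4-(methoxymethoxy)phenyl]-1-oxopropan-2-yl]-4-fluoro-5-methoxybenzoate | COc1cc([C@H](O)[C@H](C(=O)N2C(=O)OC[C@H]2Cc2ccccc2)c2cc(C(=O)OC)cc(OC)c2F)ccc1OCOC | intermediate
17 | methyl 3-[(1R,2S)-1,3-dihydroxy-1-[3-methoxy-4-(methoxymethoxy)phenyl]propan-2-yl]-4-fluoro-5-methoxybenzoate | COc1cc([C@H](O)[C@H](CO)c2cc(C(=O)OC)cc(OC)c2F)ccc1OCOC | intermediate
18 | methyl 4-fluoro-3-[(1R,2S)-1-hydroxy-1-[3-methoxy-4-(methoxymethoxy)phenyl]-3-(triphenylmethoxy)propan-2-yl]-5-methoxybenzoate | COc1cc([C@H](O)[C@H](COC(c2ccccc2)(c2ccccc2)c2ccccc2)c2cc(C(=O)OC)cc(OC)c2F)ccc1OCOC | intermediate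
19 | potassium alkoxide of 18 | COc1cc([C@H]([O-])[C@H](COC(c2ccccc2)(c2ccccc2)c2ccccc2)c2cc(C(=O)OC)cc(OC)c2F)ccc1OCOC.[K+] | intermediate
20 | methyl (2R,3S)-7-methoxy-2-[3-methoxy-4-(methoxymethoxy)phenyl]-3-[(triphenylmethoxy)methyl]-2,3-dihydro-1-benzofuran-5-carboxylate | COc1cc([C@@H]2Oc3c(OC)cc(C(=O)OC)cc3[C@H]2COC(c2ccccc2)(c2ccccc2)c2ccccc2)ccc1OCOC | intermediate
21 | [(2R,3S)-7-methoxy-2-[3-methoxy-4-(methoxymethoxy)phenyl]-3-[(triphenylmethoxy)methyl]-2,3-dihydro-1-benzofuran-5-yl]methanol | COc1cc([C@@H]2Oc3c(OC)cc(CO)cc3[C@H]2COC(c2ccccc2)(c2ccccc2)c2ccccc2)ccc1OCOC | intermediate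
22 | (2R,3S)-7-methoxy-2-[3-methoxy-4-(methoxymethoxy)phenyl]-3-[(triphenylmethoxy)methyl]-2,3-dihydro-1-benzofuran-5-carbaldehyde | COc1cc([C@@H]2Oc3c(OC)cc(C=O)cc3[C@H]2COC(c2ccccc2)(c2ccccc2)c2ccccc2)ccc1OCOC | intermediate
23 | (triphenylphosphoranylidene)acetaldehyde | O=CC=P(c1ccccc1)(c1ccccc1)c1ccccc1 | starting material
24 | (2E)-3-[(2R,3S)-7-methoxy-2-[3-methoxy-4-(methoxymethoxy)phenyl]-3-[(triphenylmethoxy)methyl]-2,3-dihydro-1-benzofuran-5-yl]prop-2-enal | COc1cc([C@@H]2Oc3c(OC)cc(/C=C/C=O)cc3[C@H]2COC(c2ccccc2)(c2ccccc2)c2ccccc2)ccc1OCOC | intermediate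
25 | balanophonin, (2E)-3-[(2R,3S)-2-(4-hydroxy-3-methoxyphenyl)-3-(hydroxymethyl)-7-methoxy-2,3-dihydro-1-benzofuran-5-yl]prop-2-enal | COc1cc([C@@H]2Oc3c(OC)cc(/C=C/C=O)cc3[C@H]2CO)ccc1O | target

## Step count and least certain steps

Total step count: 14. Longest linear sequence: 13 steps (steps 1 to 5 and 7 to 14, from 1 to 25); step 6 is a one-step side branch.

**Key step (step 10).** The most likely failure is slow addition of the alkoxide. The ester is only a moderate para acceptor, and C7a is flanked by the donating methoxy group and the branched C3 substituent. Intermolecular acyl transfer to the methyl ester, or base-induced opening of the product by deprotonation at C3, could then take over. The fallback changes the acceptor and the order of the end game; it sets out from 18 and returns at 22.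
- The ester of 18 would be reduced with i-Bu2AlH to (1R,2S)-2-[2-fluoro-5-(hydroxymethyl)-3-methoxyphenyl]-1-[3-methoxy-4-(methoxymethoxy)phenyl]-3-(triphenylmethoxy)propan-1-ol F1.
- The primary benzylic hydroxyl of F1 would be oxidised selectively with TEMPO and PhI(OAc)2, since the hindered secondary alcohol reacts much more slowly with the oxoammonium salt. This gives 4-fluoro-3-[(1R,2S)-1-hydroxy-1-[3-methoxy-4-(methoxymethoxy)phenyl]-3-(triphenylmethoxy)propan-2-yl]-5-methoxybenzaldehyde F2.
- F2 has the fluoride para to a formyl group, a clearly stronger acceptor. It would be closed with Cs2CO3 in DMF to give 22 directly, in the same number of steps as steps 10 to 12.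

**Step 2.** The fluorodediazoniation may lose material to hydrodediazoniation and to capture of the aryl cation by other nucleophiles, because the diazonium group sits between bromine and methoxy. The fallback sets out from 2 and returns at 4.
- Compound 2 would be diazotised as before to 3, and 3 hydrolysed with Cu2O and Cu(NO3)2 in water to the phenol methyl 3-bromo-4-hydroxy-5-methoxybenzoate F3.
- F3, an electron-poor phenol, would be deoxyfluorinated with 1,3-bis(2,6-diisopropylphenyl)-2,2-difluoroimidazoline and CsF in toluene at 110 °C to give 4.

**Step 8.** Two processes threaten this step: partial reduction of the aryl methyl ester, and retro-aldol cleavage or epimerisation at the aryl-bearing carbon under basic borohydride. The fallback sets out from 16 and returns at 17.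
- The auxiliary would be removed hydrolytically with LiOH and H2O2 in THF/H2O at 0 °C, giving (2R,3R)-2-[2-fluoro-3-methoxy-5-(methoxycarbonyl)phenyl]-3-hydroxy-3-[3-methoxy-4-(methoxymethoxy)phenyl]propanoic acid F4.
- The free acid of F4 would be reduced with BH3·SMe2, which reduces carboxylic acids much faster than aryl esters, to give 17.

**Step 13.** The product enal may react with a second molecule of ylide, and conversion may stall if the excess is kept low. The fallback sets out from 22 and returns at 24.
- A Horner–Wadsworth–Emmons reaction with triethyl phosphonoacetate, LiCl and DBU cannot over-homologate. It would give ethyl (2E)-3-[(2R,3S)-7-methoxy-2-[3-methoxy-4-(methoxymethoxy)phenyl]-3-[(triphenylmethoxy)methyl]-2,3-dihydro-1-benzofuran-5-yl]prop-2-enoate F5.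
- i-Bu2AlH would reduce F5 to (2E)-3-[(2R,3S)-7-methoxy-2-[3-methoxy-4-(methoxymethoxy)phenyl]-3-[(triphenylmethoxy)methyl]-2,3-dihydro-1-benzofuran-5-yl]prop-2-en-1-ol F6.
- MnO2 would oxidise F6 to 24.

**Step 14.** Once the phenol is free, acid can ionise the C2–O1 bond, and water can add to the enal during the time needed to cleave both protecting groups. The fallback removes the protecting groups before the enal exists; it sets out from 22 and returns at 25.
- Aldehyde 22 would be treated with aqueous HCl in THF to give (2R,3S)-2-(4-hydroxy-3-methoxyphenyl)-3-(hydroxymethyl)-7-methoxy-2,3-dihydro-1-benzofuran-5-carbaldehyde F7.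
- F7 would be olefinated with 23, a stabilised ylide that tolerates the free phenol and alcohol, to give 25.

## Further compounds

F1 | step 10 | (1R,2S)-2-[2-fluoro-5-(hydroxymethyl)-3-methoxyphenyl]-1-[3-methoxy-4-(methoxymethoxy)phenyl]-3-(triphenylmethoxy)propan-1-ol | COc1cc([C@H](O)[C@H](COC(c2ccccc2)(c2ccccc2)c2ccccc2)c2cc(CO)cc(OC)c2F)ccc1OCOC
F2 | step 10 | 4-fluoro-3-[(1R,2S)-1-hydroxy-1-[3-methoxy-4-(methoxymethoxy)phenyl]-3-(triphenylmethoxy)propan-2-yl]-5-methoxybenzaldehyde | COc1cc([C@H](O)[C@H](COC(c2ccccc2)(c2ccccc2)c2ccccc2)c2cc(C=O)cc(OC)c2F)ccc1OCOC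
F3 | step 2 | methyl 3-bromo-4-hydroxy-5-methoxybenzoate | COC(=O)c1cc(Br)c(O)c(OC)c1
F4 | step 8 | (2R,3R)-2-[2-fluoro-3-methoxy-5-(methoxycarbonyl)phenyl]-3-hydroxy-3-[3-methoxy-4-(methoxymethoxy)phenyl]propanoic acid | COc1cc([C@H](O)[C@H](C(=O)O)c2cc(C(=O)OC)cc(OC)c2F)ccc1OCOC
F5 | step 13 | ethyl (2E)-3-[(2R,3S)-7-methoxy-2-[3-methoxy-4-(methoxymethoxy)phenyl]-3-[(triphenylmethoxy)methyl]-2,3-dihydro-1-benzofuran-5-yl]prop-2-enoate | COc1cc([C@@H]2Oc3c(OC)cc(/C=C/C(=O)OCC)cc3[C@H]2COC(c2ccccc2)(c2ccccc2)c2ccccc2)ccc1OCOC
F6 | step 13 | (2E)-3-[(2R,3S)-7-methoxy-2-[3-methoxy-4-(methoxymethoxy)phenyl]-3-[(triphenylmethoxy)methyl]-2,3-dihydro-1-benzofuran-5-yl]prop-2-en-1-ol | COc1cc([C@@H]2Oc3c(OC)cc(/C=C/CO)cc3[C@H]2COC(c2ccccc2)(c2ccccc2)c2ccccc2)ccc1OCOC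
F7 | step 14 | (2R,3S)-2-(4-hydroxy-3-methoxyphenyl)-3-(hydroxymethyl)-7-methoxy-2,3-dihydro-1-benzofuran-5-carbaldehyde | COc1cc([C@@H]2Oc3c(OC)cc(C=O)cc3[C@H]2CO)ccc1O
A1 | alternative 1 | 2-[(2R,3R)-5-(1,3-dioxolan-2-yl)-7-methoxy-2-[3-methoxy-4-(methoxymethoxy)phenyl]-3-(prop-2-en-1-yl)-2,3-dihydro-1-benzofuran-2-yl]-4,4,5,5-tetramethyl-1,3,2-dioxaborolane | COc1cc([C@]2(B4OC(C)(C)C(C)(C)O4)Oc3c(OC)cc(C5OCCO5)cc3[C@H]2CC=C)ccc1OCOC
A2 | alternative 2 | 4-[(2R,3S)-5-bromo-7-methoxy-3-(nitromethyl)-2,3-dihydro-1-benzofuran-2-yl]-2-methoxyphenyl 2,2-dimethylpropanoate | COc1cc([C@@H]2Oc3c(OC)cc(Br)cc3[C@H]2C[N+](=O)[O-])ccc1OC(=O)C(C)(C)C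
A3 | alternative 3 | (2R,3S)-5-(1,3-dioxolan-2-yl)-2-[3-methoxy-4-(methoxymethoxy)phenyl]-3-[(methoxymethoxy)methyl]-2,3-dihydro-1-benzofuran-7-ol | COc1cc([C@@H]2Oc3c(O)cc(C4OCCO4)cc3[C@H]2COCOC)ccc1OCOC
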